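**Retrosynthetic overview**
- The target is the O5 ester of natural shikimic acid with a cis-(2S,3R)-2-aryl-7-hydroxy-2,3-dihydrobenzofuran-3-carboxylic acid bearing an (E)-acrylic acid on C4. Last cuts: silyl and acetonide groups, the ester C(=O)–O5 bond, then the C4–vinyl bond (carboxylate-directed C–H olefination; C4 is the only free ortho carbon beside C3a).
- Key cut: the O1–C7a bond of the dihydrofuran ring together with the C7–OH bond, leading back to an acyclic benzylic alkoxide tethered to a 3-bromo-2-fluorophenyl ring.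
- Enabling feature: on the benzo ring, C7a (ring oxygen O1) and C7 (phenolic OH) are two adjacent oxygen-bearing carbons next to C3a, which carries the C3–C2–O chain. This vicinal C7a–O/C7–O pair is what a 7,7a-aryne takes up in one operation, the tether forcing O onto C7a and leaving the carbanion on C7.
- The acyclic precursor comes from an auxiliary-controlled anti-aldol of 2-(3-bromo-2-fluorophenyl)acetic acid with protected 3,4-dihydroxybenzaldehyde (anti in the chain becomes cis in the ring), taken to the alcohol level so that C3 cannot epimerise during the anionic step.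
- Ring order: both benzene rings and the shikimate cyclohexene are bought; the only ring built is the dihydrofuran (key step). Temporary rings are the oxazolidinone auxiliary and the shikimate acetonide.

Key step: step 6

Remark on the chemistry: the drawn (2S,3R) centres place the C2 aryl and C3 carboxyl groups cis, the less stable arrangement, so after ring closure the route avoids base on a C3 carbonyl derivative and strong acid at the C2–O1 benzylic ether.

Abbreviations: TIPS = triisopropylsilyl; DMTr = bis(4-methoxyphenyl)(phenyl)methyl; DIC = N,N'-diisopropylcarbodiimide; TASF = tris(dimethylamino)sulfonium difluorotrimethylsilicate.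

**Step 1**
Reactants: 1 2-(3-bromo-2-fluorophenyl)acetic acid; 2 (S)-4-benzyl-1,3-oxazolidin-2-one
Product: 3 (S)-4-benzyl-3-[2-(3-bromo-2-fluorophenyl)acetyl]-1,3-oxazolidin-2-one
Conditions: PivCl, Et3N, THF, −20 °C; then 2, LiCl, rt
Reagents that add atoms: none
Why: N-acylation through the mixed pivalic anhydride (LiCl/Et3N variant) joins acid and auxiliary without a strong base that could enolise the arylacetyl group; no stereocentre is formed.

**Step 2**
Reactants: 4 3,4-dihydroxybenzaldehyde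
Product: 5 3,4-bis(triisopropylsilyloxy)benzaldehyde
Conditions: TIPSCl, imidazole, DMF, rt
Reagents that add atoms: chlorotriisopropylsilane (TIPSCl), CC(C)[Si](Cl)(C(C)C)C(C)C
Why: Standard O-silylation of both phenols; aryl TIPS ethers should survive organolithiums and hot bicarbonate later and fall to fluoride at the end.

**Step 3**
Reactants: 3 (S)-4-benzyl-3-[2-(3-bromo-2-fluorophenyl)acetyl]-1,3-oxazolidin-2-one; 5 3,4-bis(triisopropylsilyloxy)benzaldehyde
Product: 7 (S)-4-benzyl-3-[(2R,3S)-2-(3-bromo-2-fluorophenyl)-3-hydroxy-3-[3,4-bis(triisopropylsilyloxy)phenyl]propanoyl]-1,3-oxazolidin-2-one, via trimethylsilyl ether 6 (not isolated)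
Conditions: MgCl2 (20 mol %), Et3N, TMSCl, EtOAc, rt; then 1 M HCl, THF
Reagents that add atoms: none
Why: Magnesium-halide-catalysed direct anti-aldol of an Evans-type imide: soft enolisation gives the Mg-chelated Z-enolate, the aromatic aldehyde adds in a boat transition state to the face opposite the benzyl group (C2 R as in chelate-controlled alkylations, C3 S, anti), TMSCl traps the aldolate so the addition cannot reverse, and the acidic work-up cleaves the TMS ether.

**Step 4**
Reactants: 7 (S)-4-benzyl-3-[(2R,3S)-2-(3-bromo-2-fluorophenyl)-3-hydroxy-3-[3,4-bis(triisopropylsilyloxy)phenyl]propanoyl]-1,3-oxazolidin-2-one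
Product: 8 (1S,2S)-2-(3-bromo-2-fluorophenyl)-1-[3,4-bis(triisopropylsilyloxy)phenyl]propane-1,3-diol
Conditions: LiBH4, H2O (1 equiv), Et2O, 0 °C
Reagents that add atoms: none
Why: Reductive cleavage of the imide by LiBH4 gives the primary alcohol and returns the auxiliary; neither stereocentre is touched (the descriptor at C2 changes only by priority), and C2 no longer carries a carbonyl and so cannot epimerise.

**Step 5**
Reactants: 8 (1S,2S)-2-(3-bromo-2-fluorophenyl)-1-[3,4-bis(triisopropylsilyloxy)phenyl]propane-1,3-diol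
Product: 9 (1S,2S)-3-[bis(4-methoxyphenyl)(phenyl)methoxy]-2-(3-bromo-2-fluorophenyl)-1-[3,4-bis(triisopropylsilyloxy)phenyl]propan-1-ol
Conditions: DMTrCl, Et3N, 4-(dimethylamino)pyridine (cat.), CH2Cl2, 0 °C → rt
Reagents that add atoms: 4,4'-dimethoxytrityl chloride (DMTrCl), COc1ccc(cc1)C(Cl)(c1ccccc1)c1ccc(OC)cc1
Why: Tritylation is selective for the primary hydroxyl, which must be capped because it too could reach the aryne carbon through a five-membered ring, and a trityl-type ether cannot migrate to the neighbouring alkoxide as a silyl group could.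

**Step 6**
Reactants: 9 (1S,2S)-3-[bis(4-methoxyphenyl)(phenyl)methoxy]-2-(3-bromo-2-fluorophenyl)-1-[3,4-bis(triisopropylsilyloxy)phenyl]propan-1-ol
Product: 13 (2S,3S)-2-[3,4-bis(triisopropylsilyloxy)phenyl]-3-{[bis(4-methoxyphenyl)(phenyl)methoxy]methyl}-2,3-dihydro-1-benzofuran-7-ol, via aryne alkoxide 10 (not isolated), via 7-lithio-dihydrobenzofuran 11 (not isolated), via lithium arylborate 12 (not isolated)
Conditions: n-BuLi (1.0 equiv), THF (0.01 M), −78 °C; t-BuLi (2.0 equiv), −100 °C, then −30 °C; B(OMe)3, −78 °C → rt; H2O2 (30 %), aq NaHCO3, 0 °C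
Reagents that add atoms: hydrogen peroxide, OO
Why: Deprotonation gives the lithium alkoxide, t-BuLi exchanges bromine for lithium at C7, and on warming the 2-fluoroaryllithium loses LiF to give the 7,7a-aryne 10, whose in-plane π bond is attacked at C7a by the tethered alkoxide to give aryllithium 11; B(OMe)3 captures the C7 carbanion as borate 12 and peroxide oxidises C–B to C–OH. The closest known reaction types are anionic aryne cyclisations of tethered nitrogen and carbon nucleophiles with electrophilic quench of the new ortho-lithiated position, and the addition of alkoxides to arynes. The dihydrofuran ring closes by a 5-exo-dig nucleophilic addition of oxygen to the proximal aryne carbon (bond O1–C7a), which is geometrically easy because the new ring is coplanar with the arene. No stereocentre is created: both new bonds are made at aryl carbons, so the anti arrangement of 9 (set in step 3) is carried unchanged into the cis C2/C3 ring. The step needs site selectivity (O on C7a, metal then O on C7) and chemoselectivity (tethered alkoxide versus external organolithium or the primary oxygen): the halogen pattern lets only the 7,7a-aryne form, the three-atom tether from C3a cannot reach C7, all alkyllithium is consumed at −100 °C before LiF is lost under high dilution, and the primary oxygen is capped.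

**Step 7**
Reactants: 13 (2S,3S)-2-[3,4-bis(triisopropylsilyloxy)phenyl]-3-{[bis(4-methoxyphenyl)(phenyl)methoxy]methyl}-2,3-dihydro-1-benzofuran-7-ol
Product: 14 (2S,3S)-2-[3,4-bis(triisopropylsilyloxy)phenyl]-3-{[bis(4-methoxyphenyl)(phenyl)methoxy]methyl}-7-(triisopropylsilyloxy)-2,3-dihydro-1-benzofuran
Conditions: TIPSCl, imidazole, DMF, rt
Reagents that add atoms: chlorotriisopropylsilane (TIPSCl), CC(C)[Si](Cl)(C(C)C)C(C)C
Why: Phenol silylation under imidazole buffering (the DMTr ether tolerates it) masks the electron-rich phenol before the oxidations and the acylation.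

**Step 8**
Reactants: 14 (2S,3S)-2-[3,4-bis(triisopropylsilyloxy)phenyl]-3-{[bis(4-methoxyphenyl)(phenyl)methoxy]methyl}-7-(triisopropylsilyloxy)-2,3-dihydro-1-benzofuran
Product: 15 [(2S,3S)-2-[3,4-bis(triisopropylsilyloxy)phenyl]-7-(triisopropylsilyloxy)-2,3-dihydro-1-benzofuran-3-yl]methanol
Conditions: Cl2CHCO2H (3 % v/v), MeOH (10 equiv), CH2Cl2, 0 °C, minutes
Reagents that add atoms: none
Why: Acid-catalysed detritylation: the DMTr ether ionises within minutes in dilute dichloroacetic acid and methanol traps the cation, conditions under which aryl silyl ethers and the C2–O1 benzylic ether of the cis ring should stay intact.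

**Step 9**
Reactants: 15 [(2S,3S)-2-[3,4-bis(triisopropylsilyloxy)phenyl]-7-(triisopropylsilyloxy)-2,3-dihydro-1-benzofuran-3-yl]methanol
Product: 16 (2S,3R)-2-[3,4-bis(triisopropylsilyloxy)phenyl]-7-(triisopropylsilyloxy)-2,3-dihydro-1-benzofuran-3-carboxylic acid
Conditions: 2,2,6,6-tetramethylpiperidine-1-oxyl (20 mol %), PhI(OAc)2, MeCN/pH 7 phosphate buffer, 0 °C → rt
Reagents that add atoms: water, O
Why: Nitroxyl-catalysed oxidation with PhI(OAc)2 in aqueous acetonitrile takes the primary alcohol through the aldehyde hydrate straight to the acid near neutrality, so the epimerisable cis aldehyde is neither accumulated nor exposed to base (the descriptor at C3 changes only by priority).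

**Step 10**
Reactants: 17 acryloyl chloride; 18 2-(trimethylsilyl)ethanol
Product: 19 2-(trimethylsilyl)ethyl acrylate
Conditions: Et3N, CH2Cl2, 0 °C
Reagents that add atoms: none
Why: Simple O-acylation of a primary alcohol by an acid chloride gives an acrylate whose ester is later removable by fluoride.

**Step 11**
Reactants: 16 (2S,3R)-2-[3,4-bis(triisopropylsilyloxy)phenyl]-7-(triisopropylsilyloxy)-2,3-dihydro-1-benzofuran-3-carboxylic acid; 19 2-(trimethylsilyl)ethyl acrylate
Product: 20 (2S,3R)-2-[3,4-bis(triisopropylsilyloxy)phenyl]-7-(triisopropylsilyloxy)-4-{(E)-3-oxo-3-[2-(trimethylsilyl)ethoxy]prop-1-enyl}-2,3-dihydro-1-benzofuran-3-carboxylic acid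
Conditions: Pd(OAc)2 (10 mol %), N-acetyl-L-isoleucine (20 mol %), KHCO3 (2 equiv), O2 (1 atm), t-AmylOH, 85 °C; then 1 M HCl
Reagents that add atoms: none
Why: Carboxylate-directed ortho C–H olefination by divalent palladium with a mono-N-protected amino acid ligand (Fujiwara–Moritani type oxidative Heck), precedented on trans-configured 2-aryl-dihydrobenzofuran-3-carboxylic acids: the C3 carboxylate forms a six-membered palladacycle at C4, the only ortho C–H left beside C3a, insertion and β-hydride elimination give the E-alkene, and a carboxylate α-carbon should not epimerise under bicarbonate.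

**Step 12**
Reactants: 21 (−)-shikimic acid [(3R,4S,5R)-3,4,5-trihydroxycyclohex-1-ene-1-carboxylic acid]
Product: 22 3,4-O-isopropylideneshikimic acid
Conditions: 2,2-dimethoxypropane, p-toluenesulfonic acid monohydrate (cat.), acetone, rt
Reagents that add atoms: 2,2-dimethoxypropane, COC(C)(C)OC
Why: Acid-catalysed transketalisation closes the five-membered acetonide only on the cis 3,4-diol and leaves the trans 5-OH free.

**Step 13**
Reactants: 22 3,4-O-isopropylideneshikimic acid; 18 2-(trimethylsilyl)ethanol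
Product: 23 2-(trimethylsilyl)ethyl 3,4-O-isopropylideneshikimate
Conditions: DIC, 4-(dimethylamino)pyridine (cat.), 18 (5 equiv), CH2Cl2, 0 °C → rt
Reagents that add atoms: none
Why: Steglich esterification in which the primary alcohol, used in excess, outcompetes the hindered secondary 5-OH of a second molecule.

**Step 14**
Reactants: 20 (2S,3R)-2-[3,4-bis(triisopropylsilyloxy)phenyl]-7-(triisopropylsilyloxy)-4-{(E)-3-oxo-3-[2-(trimethylsilyl)ethoxy]prop-1-enyl}-2,3-dihydro-1-benzofuran-3-carboxylic acid; 23 2-(trimethylsilyl)ethyl 3,4-O-isopropylideneshikimate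
Product: 24 2-(trimethylsilyl)ethyl 5-O-{[(2S,3R)-2-[3,4-bis(triisopropylsilyloxy)phenyl]-7-(triisopropylsilyloxy)-4-{(E)-3-oxo-3-[2-(trimethylsilyl)ethoxy]prop-1-enyl}-2,3-dihydro-1-benzofuran-3-yl]carbonyl}-3,4-O-isopropylideneshikimate
Conditions: DIC, 4-(dimethylamino)pyridine (10 mol %), CH2Cl2, −20 → 0 °C
Reagents that add atoms: none
Why: Steglich esterification at low temperature with only catalytic nucleophilic base and no amine base, to limit enolisation of the activated cis acid; acylation at O5 does not touch C5, so the natural configuration of the shikimate is retained.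

**Step 15**
Reactants: 24 2-(trimethylsilyl)ethyl 5-O-{[(2S,3R)-2-[3,4-bis(triisopropylsilyloxy)phenyl]-7-(triisopropylsilyloxy)-4-{(E)-3-oxo-3-[2-(trimethylsilyl)ethoxy]prop-1-enyl}-2,3-dihydro-1-benzofuran-3-yl]carbonyl}-3,4-O-isopropylideneshikimate
Product: 25 5-O-{[(2S,3R)-4-[(E)-2-carboxyethenyl]-2-(3,4-dihydroxyphenyl)-7-hydroxy-2,3-dihydro-1-benzofuran-3-yl]carbonyl}-3,4-O-isopropylideneshikimic acid
Conditions: TASF (8 equiv), DMF, 0 °C, argon; then aq HCl to pH 3
Reagents that add atoms: none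
Why: Fluoride-induced desilylation cleaves the three aryl Si–O bonds and fragments both 2-(trimethylsilyl)ethyl esters (ethene and Me3SiF) without acid; the acetonide is kept so that no free hydroxyl sits next to the O5 ester while the medium is basic (no acyl migration), and the cold, short reaction with acidic quench limits enolisation at C3.

**Step 16**
Reactants: 25 5-O-{[(2S,3R)-4-[(E)-2-carboxyethenyl]-2-(3,4-dihydroxyphenyl)-7-hydroxy-2,3-dihydro-1-benzofuran-3-yl]carbonyl}-3,4-O-isopropylideneshikimic acid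
Product: 26 5-O-{[(2S,3R)-4-[(E)-2-carboxyethenyl]-2-(3,4-dihydroxyphenyl)-7-hydroxy-2,3-dihydro-1-benzofuran-3-yl]carbonyl}shikimic acid (target)
Conditions: AcOH/H2O (4:1), 40 °C
Reagents that add atoms: none
Why: Mild aqueous acetic acid should hydrolyse the allylic cis-fused acetonide while being too weak to ionise the C2–O1 benzylic ether or to move the acyl group (acyl migration in shikimate esters is base-mediated).

**Compound list**
1 | 2-(3-bromo-2-fluorophenyl)acetic acid | OC(=O)Cc1cccc(Br)c1F | starting material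
2 | (S)-4-benzyl-1,3-oxazolidin-2-one | O=C1N[C@@H](Cc2ccccc2)CO1 | starting material
3 | (S)-4-benzyl-3-[2-(3-bromo-2-fluorophenyl)acetyl]-1,3-oxazolidin-2-one | O=C(Cc1cccc(Br)c1F)N1[C@@H](Cc2ccccc2)COC1=O | intermediate
4 | 3,4-dihydroxybenzaldehyde | O=Cc1ccc(O)c(O)c1 | starting material
5 | 3,4-bis(triisopropylsilyloxy)benzaldehyde | O=Cc1ccc(O[Si](C(C)C)(C(C)C)C(C)C)c(O[Si](C(C)C)(C(C)C)C(C)C)c1 | intermediate
6 | (S)-4-benzyl-3-[(2R,3S)-2-(3-bromo-2-fluorophenyl)-3-[3,4-bis(triisopropylsilyloxy)phenyl]-3-(trimethylsilyloxy)propanoyl]-1,3-oxazolidin-2-one | O=C([C@H](c1cccc(Br)c1F)[C@H](O[Si](C)(C)C)c1ccc(O[Si](C(C)C)(C(C)C)C(C)C)c(O[Si](C(C)C)(C(C)C)C(C)C)c1)N1[C@@H](Cc2ccccc2)COC1=O | intermediate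
7 | (S)-4-benzyl-3-[(2R,3S)-2-(3-bromo-2-fluorophenyl)-3-hydroxy-3-[3,4-bis(triisopropylsilyloxy)phenyl]propanoyl]-1,3-oxazolidin-2-one | O=C([C@H](c1cccc(Br)c1F)[C@H](O)c1ccc(O[Si](C(C)C)(C(C)C)C(C)C)c(O[Si](C(C)C)(C(C)C)C(C)C)c1)N1[C@@H](Cc2ccccc2)COC1=O | intermediate
8 | (1S,2S)-2-(3-bromo-2-fluorophenyl)-1-[3,4-bis(triisopropylsilyloxy)phenyl]propane-1,3-diol | OC[C@H](c1cccc(Br)c1F)[C@H](O)c1ccc(O[Si](C(C)C)(C(C)C)C(C)C)c(O[Si](C(C)C)(C(C)C)C(C)C)c1 | intermediate
9 | (1S,2S)-3-[bis(4-methoxyphenyl)(phenyl)methoxy]-2-(3-bromo-2-fluorophenyl)-1-[3,4-bis(triisopropylsilyloxy)phenyl]propan-1-ol | COc1ccc(cc1)C(OC[C@H](c1cccc(Br)c1F)[C@H](O)c1ccc(O[Si](C(C)C)(C(C)C)C(C)C)c(O[Si](C(C)C)(C(C)C)C(C)C)c1)(c1ccccc1)c1ccc(OC)cc1 | intermediate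
10 | lithium (1S,2S)-3-[bis(4-methoxyphenyl)(phenyl)methoxy]-2-(2,3-didehydrophenyl)-1-[3,4-bis(triisopropylsilyloxy)phenyl]propan-1-olate (aryne) | COc1ccc(cc1)C(OC[C@H](C1=CC=CC#C1)[C@H](O[Li])c1ccc(O[Si](C(C)C)(C(C)C)C(C)C)c(O[Si](C(C)C)(C(C)C)C(C)C)c1)(c1ccccc1)c1ccc(OC)cc1 | intermediate
11 | [(2S,3S)-2-[3,4-bis(triisopropylsilyloxy)phenyl]-3-{[bis(4-methoxyphenyl)(phenyl)methoxy]methyl}-2,3-dihydro-1-benzofuran-7-yl]lithium | c1ccc([Li])c2c1[C@@H](COC(c1ccc(OC)cc1)(c1ccccc1)c1ccc(OC)cc1)[C@@H](c1ccc(O[Si](C(C)C)(C(C)C)C(C)C)c(O[Si](C(C)C)(C(C)C)C(C)C)c1)O2 | intermediate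
12 | lithium trimethoxy[(2S,3S)-2-[3,4-bis(triisopropylsilyloxy)phenyl]-3-{[bis(4-methoxyphenyl)(phenyl)methoxy]methyl}-2,3-dihydro-1-benzofuran-7-yl]borate | c1ccc([B-](OC)(OC)OC)c2c1[C@@H](COC(c1ccc(OC)cc1)(c1ccccc1)c1ccc(OC)cc1)[C@@H](c1ccc(O[Si](C(C)C)(C(C)C)C(C)C)c(O[Si](C(C)C)(C(C)C)C(C)C)c1)O2.[Li+] | intermediate
13 | (2S,3S)-2-[3,4-bis(triisopropylsilyloxy)phenyl]-3-{[bis(4-methoxyphenyl)(phenyl)methoxy]methyl}-2,3-dihydro-1-benzofuran-7-ol | c1ccc(O)c2c1[C@@H](COC(c1ccc(OC)cc1)(c1ccccc1)c1ccc(OC)cc1)[C@@H](c1ccc(O[Si](C(C)C)(C(C)C)C(C)C)c(O[Si](C(C)C)(C(C)C)C(C)C)c1)O2 | intermediate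
14 | (2S,3S)-2-[3,4-bis(triisopropylsilyloxy)phenyl]-3-{[bis(4-methoxyphenyl)(phenyl)methoxy]methyl}-7-(triisopropylsilyloxy)-2,3-dihydro-1-benzofuran | c1ccc(O[Si](C(C)C)(C(C)C)C(C)C)c2c1[C@@H](COC(c1ccc(OC)cc1)(c1ccccc1)c1ccc(OC)cc1)[C@@H](c1ccc(O[Si](C(C)C)(C(C)C)C(C)C)c(O[Si](C(C)C)(C(C)C)C(C)C)c1)O2 | intermediate
15 | [(2S,3S)-2-[3,4-bis(triisopropylsilyloxy)phenyl]-7-(triisopropylsilyloxy)-2,3-dihydro-1-benzofuran-3-yl]methanol | c1ccc(O[Si](C(C)C)(C(C)C)C(C)C)c2c1[C@@H](CO)[C@@H](c1ccc(O[Si](C(C)C)(C(C)C)C(C)C)c(O[Si](C(C)C)(C(C)C)C(C)C)c1)O2 | intermediate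
16 | (2S,3R)-2-[3,4-bis(triisopropylsilyloxy)phenyl]-7-(triisopropylsilyloxy)-2,3-dihydro-1-benzofuran-3-carboxylic acid | c1ccc(O[Si](C(C)C)(C(C)C)C(C)C)c2c1[C@@H](C(=O)O)[C@@H](c1ccc(O[Si](C(C)C)(C(C)C)C(C)C)c(O[Si](C(C)C)(C(C)C)C(C)C)c1)O2 | intermediate
17 | acryloyl chloride | C=CC(=O)Cl | starting material
18 | 2-(trimethylsilyl)ethanol | OCC[Si](C)(C)C | starting material
19 | 2-(trimethylsilyl)ethyl acrylate | C=CC(=O)OCC[Si](C)(C)C | intermediate
20 | (2S,3R)-2-[3,4-bis(triisopropylsilyloxy)phenyl]-7-(triisopropylsilyloxy)-4-{(E)-3-oxo-3-[2-(trimethylsilyl)ethoxy]prop-1-enyl}-2,3-dihydro-1-benzofuran-3-carboxylic acid | C[Si](C)(C)CCOC(=O)/C=C/c1ccc(O[Si](C(C)C)(C(C)C)C(C)C)c2c1[C@@H](C(=O)O)[C@@H](c1ccc(O[Si](C(C)C)(C(C)C)C(C)C)c(O[Si](C(C)C)(C(C)C)C(C)C)c1)O2 | intermediate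
21 | (−)-shikimic acid | O[C@@H]1CC(C(=O)O)=C[C@@H](O)[C@H]1O | starting material
22 | 3,4-O-isopropylideneshikimic acid | O[C@@H]1CC(C(=O)O)=C[C@H]2OC(C)(C)O[C@H]21 | intermediate
23 | 2-(trimethylsilyl)ethyl 3,4-O-isopropylideneshikimate | O[C@@H]1CC(C(=O)OCC[Si](C)(C)C)=C[C@H]2OC(C)(C)O[C@H]21 | intermediate
24 | 2-(trimethylsilyl)ethyl 5-O-{[(2S,3R)-2-[3,4-bis(triisopropylsilyloxy)phenyl]-7-(triisopropylsilyloxy)-4-{(E)-3-oxo-3-[2-(trimethylsilyl)ethoxy]prop-1-enyl}-2,3-dihydro-1-benzofuran-3-yl]carbonyl}-3,4-O-isopropylideneshikimate | C[Si](C)(C)CCOC(=O)/C=C/c1ccc(O[Si](C(C)C)(C(C)C)C(C)C)c2c1[C@@H](C(=O)O[C@@H]1CC(C(=O)OCC[Si](C)(C)C)=C[C@H]3OC(C)(C)O[C@H]31)[C@@H](c1ccc(O[Si](C(C)C)(C(C)C)C(C)C)c(O[Si](C(C)C)(C(C)C)C(C)C)c1)O2 | intermediate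
25 | 5-O-{[(2S,3R)-4-[(E)-2-carboxyethenyl]-2-(3,4-dihydroxyphenyl)-7-hydroxy-2,3-dihydro-1-benzofuran-3-yl]carbonyl}-3,4-O-isopropylideneshikimic acid | OC(=O)/C=C/c1ccc(O)c2c1[C@@H](C(=O)O[C@@H]1CC(C(=O)O)=C[C@H]3OC(C)(C)O[C@H]31)[C@@H](c1ccc(O)c(O)c1)O2 | intermediate
26 | 5-O-{[(2S,3R)-4-[(E)-2-carboxyethenyl]-2-(3,4-dihydroxyphenyl)-7-hydroxy-2,3-dihydro-1-benzofuran-3-yl]carbonyl}shikimic acid | O=C(O)/C=C/c1ccc(O)c2c1[C@@H](C(=O)O[C@@H]1CC(C(=O)O)=C[C@@H](O)[C@H]1O)[C@@H](c1ccc(O)c(O)c1)O2 | target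

**Step count**
Total: 16 steps. Longest linear sequence: 12 steps (1 → 3 → 7 → 8 → 9 → 13 → 14 → 15 → 16 → 20 → 24 → 25 → 26; steps 1, 3, 4, 5, 6, 7, 8, 9, 11, 14, 15, 16).

**Steps most likely to fail**

Step 6. What may go wrong: the aryne may be captured by residual organolithium or by a second substrate molecule faster than the lithium alkoxide closes the ring, or the C7 aryllithium may be protonated before it meets the borate, so that ring closure and oxygenation are not both delivered. Fallback: starting from 9, the same O1–C7a bond is closed without an aryne by intramolecular addition–elimination of the potassium alkoxide at the C–F carbon (KN(SiMe3)2, THF/DMPU, 60 °C; the ortho bromine activates inductively and stays in place). This should give (2S,3S)-7-bromo-2-[3,4-bis(triisopropylsilyloxy)phenyl]-3-{[bis(4-methoxyphenyl)(phenyl)methoxy]methyl}-2,3-dihydro-1-benzofuran F1. Bromine–lithium exchange (n-BuLi, THF, −78 °C), B(OMe)3 and H2O2/NaHCO3 then turn C7–Br into C7–OH, and the route is rejoined at 13.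

Step 14. What may go wrong: acylation of the hindered secondary O5 by the hindered activated acid may be slow, leaving time for enolisation or ketene formation at C3 and hence cis-to-trans epimerisation or β-elimination of the O1 phenoxide. Fallback: the same ester bond is made with the acid as nucleophile, so the carboxyl is never activated. Starting from 23, Mitsunobu inversion with 4-nitrobenzoic acid (PPh3, diisopropyl azodicarboxylate, THF) should give 2-(trimethylsilyl)ethyl 5-epi-3,4-O-isopropylidene-5-O-(4-nitrobenzoyl)shikimate F2. K2CO3 in MeOH at 0 °C removes the nitrobenzoate to give 2-(trimethylsilyl)ethyl 5-epi-3,4-O-isopropylideneshikimate F3. A second Mitsunobu reaction of F3 with acid 20 (PPh3, diisopropyl azodicarboxylate, toluene, 0 °C) inverts C5 back to the natural configuration and rejoins the route at 24.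

Step 11. What may go wrong: palladation at C4 of the crowded cis acid may fail or be diverted (palladation of the cis C2 aryl ring, catalyst deactivation, loss of aryl silyl ethers in hot bicarbonate). Fallback: the acrylate is installed by halogenation and cross-coupling, using the phenol made in step 6, which is para to C4. Starting from 13, N-bromosuccinimide (CH2Cl2, −78 °C) should brominate para to the free phenol to give (2S,3S)-4-bromo-2-[3,4-bis(triisopropylsilyloxy)phenyl]-3-{[bis(4-methoxyphenyl)(phenyl)methoxy]methyl}-2,3-dihydro-1-benzofuran-7-ol F4. Mizoroki–Heck coupling with 19 (Pd(OAc)2, P(o-tol)3, Et3N, DMF, 90 °C; no epimerisable centre is present at this stage) should give 2-(trimethylsilyl)ethyl (E)-3-[(2S,3S)-2-[3,4-bis(triisopropylsilyloxy)phenyl]-3-{[bis(4-methoxyphenyl)(phenyl)methoxy]methyl}-7-hydroxy-2,3-dihydro-1-benzofuran-4-yl]prop-2-enoate F5. TIPSCl/imidazole gives its 7-O-triisopropylsilyl ether F6. Cl2CHCO2H/MeOH removes the DMTr group to give 2-(trimethylsilyl)ethyl (E)-3-[(2S,3S)-2-[3,4-bis(triisopropylsilyloxy)phenyl]-3-(hydroxymethyl)-7-(triisopropylsilyloxy)-2,3-dihydro-1-benzofuran-4-yl]prop-2-enoate F7. The nitroxyl/PhI(OAc)2 oxidation of step 9 applied to F7 rejoins the route at 20.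

**Further compounds**
F1 | step 6 | (2S,3S)-7-bromo-2-[3,4-bis(triisopropylsilyloxy)phenyl]-3-{[bis(4-methoxyphenyl)(phenyl)methoxy]methyl}-2,3-dihydro-1-benzofuran | c1ccc(Br)c2c1[C@@H](COC(c1ccc(OC)cc1)(c1ccccc1)c1ccc(OC)cc1)[C@@H](c1ccc(O[Si](C(C)C)(C(C)C)C(C)C)c(O[Si](C(C)C)(C(C)C)C(C)C)c1)O2
F2 | step 14 | 2-(trimethylsilyl)ethyl 5-epi-3,4-O-isopropylidene-5-O-(4-nitrobenzoyl)shikimate | O=C(O[C@H]1CC(C(=O)OCC[Si](C)(C)C)=C[C@H]2OC(C)(C)O[C@H]21)c1ccc(cc1)[N+](=O)[O-]
F3 | step 14 | 2-(trimethylsilyl)ethyl 5-epi-3,4-O-isopropylideneshikimate | O[C@H]1CC(C(=O)OCC[Si](C)(C)C)=C[C@H]2OC(C)(C)O[C@H]21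
F4 | step 11 | (2S,3S)-4-bromo-2-[3,4-bis(triisopropylsilyloxy)phenyl]-3-{[bis(4-methoxyphenyl)(phenyl)methoxy]methyl}-2,3-dihydro-1-benzofuran-7-ol | Brc1ccc(O)c2c1[C@@H](COC(c1ccc(OC)cc1)(c1ccccc1)c1ccc(OC)cc1)[C@@H](c1ccc(O[Si](C(C)C)(C(C)C)C(C)C)c(O[Si](C(C)C)(C(C)C)C(C)C)c1)O2
F5 | step 11 | 2-(trimethylsilyl)ethyl (E)-3-[(2S,3S)-2-[3,4-bis(triisopropylsilyloxy)phenyl]-3-{[bis(4-methoxyphenyl)(phenyl)methoxy]methyl}-7-hydroxy-2,3-dihydro-1-benzofuran-4-yl]prop-2-enoate | C[Si](C)(C)CCOC(=O)/C=C/c1ccc(O)c2c1[C@@H](COC(c1ccc(OC)cc1)(c1ccccc1)c1ccc(OC)cc1)[C@@H](c1ccc(O[Si](C(C)C)(C(C)C)C(C)C)c(O[Si](C(C)C)(C(C)C)C(C)C)c1)O2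
F6 | step 11 | 2-(trimethylsilyl)ethyl (E)-3-[(2S,3S)-2-[3,4-bis(triisopropylsilyloxy)phenyl]-3-{[bis(4-methoxyphenyl)(phenyl)methoxy]methyl}-7-(triisopropylsilyloxy)-2,3-dihydro-1-benzofuran-4-yl]prop-2-enoate | C[Si](C)(C)CCOC(=O)/C=C/c1ccc(O[Si](C(C)C)(C(C)C)C(C)C)c2c1[C@@H](COC(c1ccc(OC)cc1)(c1ccccc1)c1ccc(OC)cc1)[C@@H](c1ccc(O[Si](C(C)C)(C(C)C)C(C)C)c(O[Si](C(C)C)(C(C)C)C(C)C)c1)O2
F7 | step 11 | 2-(trimethylsilyl)ethyl (E)-3-[(2S,3S)-2-[3,4-bis(triisopropylsilyloxy)phenyl]-3-(hydroxymethyl)-7-(triisopropylsilyloxy)-2,3-dihydro-1-benzofuran-4-yl]prop-2-enoate | C[Si](C)(C)CCOC(=O)/C=C/c1ccc(O[Si](C(C)C)(C(C)C)C(C)C)c2c1[C@@H](CO)[C@@H](c1ccc(O[Si](C(C)C)(C(C)C)C(C)C)c(O[Si](C(C)C)(C(C)C)C(C)C)c1)O2
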